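(The numbers of this flask are made up; the result is computed.)

A mole of reagent makes at most one mole of target, so I count this flask in moles of target per mole of reagent charged.

    second substrate + reagent → second product (k1 = 1.2 /M/min)
    starting material + reagent → target (k2 = 44 /M/min)
    starting material → decomposition product (k3 = 8.1 × 10⁻⁵ /min)
    starting material + target → side product (k4 = 3.2 /M/min)
    starting material + second substrate → cross product (k5 = 1.9 /M/min)

| flask | starting material | reagent | second substrate | time |
|---|---|---|---|---|
| eta | 0.050 M | 0.0380 M | 0.250 M | 20 min |
| delta | 0.050 M | 0.0250 M | 0.250 M | 20 min |

- in percentages every species weighs as the starting material in it: one side product counts as two
- run time (eta): 20 min

- which of the two there is more of at the end, eta (target / cross product)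
- which of the two there is more of at the end, delta (target / cross product)
- how much target is there at the end, in percent of the starting material charged: eta
- how much target is there at the end, in percent of the starting material charged: delta

I take the time first. In delta, with the other concentrations as charged, starting material has a half-life of 0.63 min by the step with reagent and 1.5 min by the step with second substrate, both shorter than the run of 20 min. The run is much shorter than the 140 h half-life of starting material by decomposition. So by hand a longer run adds nothing, and I reckon the end state, assuming starting material and reagent both used up.

Reagent is the limiting reagent in eta and delta, which gives two shares. F, the share of reagent taken at the start by starting material rather than second substrate, is 88.0% in both flasks. S, the selectivity, is the starting share of starting material taken by reagent rather than by the pseudo-first-order cross reaction: 77.9% in eta and 69.8% in delta. As a rule of thumb, with both shares frozen at the start and the step to side product left out, I multiply them into G, the target per mole of reagent charged: 68.5% in eta and, in delta, 61.5%.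

By hand, more reagent raises both the equivalents and S, more starting material lowers the equivalents and raises F, and more second substrate lowers F and S. Multiplying G by the equivalents gives 52.1% target in eta and 30.7% in delta. If I book the rest as cross product, eta favours target and delta cross product.

The forecast gives target at 48% for eta and cross product with 32% target for delta, saying “With more reagent in eta the target narrowly beats the cross product”. Eta ends with 49.7% target against 39.9% cross product, and delta with 33.7% against 55.3%. Moved alone by one common factor, the settings shift the target in eta in this order: reagent (11 points), then starting material (9.1 points), then second substrate (3.1 points), then time (under 0.05 points).

Delta's reading is 67.4% target per mole of reagent charged, against G of 61.5%. A neighbouring flask repeats delta with 0.010 M reagent, which is 0.200 equiv. There F stays, S falls, and G becomes 42.3%, so I reckon 8.46% target. That flask ends with 13.2% target and 79.8% cross product.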